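**Retrosynthetic overview**

1. The strategy rests on one feature: C2 of the 1,4-benzodioxane (ring O1–C2–C3–O4–C4a–C8a) carries ring A, a 4-hydroxy-3,5-dimethoxyphenyl group. Its para hydroxyl makes the benzylic C2–O1 bond ionisable through a para-quinone methide, so C2 can be set last and only C3 must carry the absolute configuration.
2. End game: the C7 (E)-3-hydroxypropenyl chain is cut back to a C7 aldehyde (Wittig olefination, then i-Bu2AlH), because a cinnamyl alcohol would not survive the acid ring closure.
3. Key disconnection O1–C2: the trans-(2S,3S) dioxane aldehyde comes from an open aryl glycerol aryl ether with both phenols free, C3 fixed as S and C2 a mixture of epimers.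
4. C2–ring A bond: an aryllithium from allyl-protected 4-bromo-2,6-dimethoxyphenol adds to an α-aryloxy aldehyde. O4–C3 bond: Mitsunobu inversion of silylated methyl (R)-glycerate with 3-O-allylated 3,4-dihydroxy-5-methoxybenzaldehyde.
5. Ring order: rings A and B are bought; the dioxane is the only ring formed, in step 11.

Key step: step 11

Remark: the benzodioxane is numbered O1, C2 (ring A), C3 (CH2OH), O4, C4a, C5 (OMe), C7 (side chain), C8a, and ring B is the benzo ring. The glycerate-derived carbon keeps one spatial arrangement from step 4 onward; its CIP letter changes only where substituent priorities change (compound 15).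

**Route**

Step 1
Reactants: 1 methyl (R)-2,2-dimethyl-1,3-dioxolane-4-carboxylate
Product: 2 methyl (R)-2,3-dihydroxypropanoate
Conditions: Amberlyst 15 (H+ form), MeOH, rt; filter, concentrate
Reagents that add atoms: none
Why: Acid-catalysed transketalisation (acetonide methanolysis) should free the diol without touching the ester or the stereocentre, which takes no part in any bond change.

Step 2
Reactants: 2 methyl (R)-2,3-dihydroxypropanoate
Product: 3 methyl (R)-3-[(tert-butyldimethylsilyl)oxy]-2-hydroxypropanoate
Conditions: TBSCl (1.05 equiv), imidazole, CH2Cl2, 0 °C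
Reagents that add atoms: tert-butyldimethylsilyl chloride, CC(C)(C)[Si](C)(C)Cl
Why: Selective silylation of the primary hydroxyl by a bulky silyl chloride should leave the hindered, less nucleophilic α-hydroxy ester OH free for the Mitsunobu reaction.

Step 3
Reactants: 4 3,4-dihydroxy-5-methoxybenzaldehyde
Product: 5 3-(allyloxy)-4-hydroxy-5-methoxybenzaldehyde
Conditions: NaH (2.2 equiv), DMSO, rt; allyl bromide (1.0 equiv), rt; then aq. HCl
Reagents that add atoms: allyl bromide, C=CCBr
Why: Regioselective Williamson mono-alkylation of the catechol dianion should occur at the 3-phenoxide, because the 4-phenoxide is delocalised into the para formyl group and flanked by two ortho substituents, so the allyl group lands on the oxygen that becomes O1.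

Step 4
Reactants: 5 3-(allyloxy)-4-hydroxy-5-methoxybenzaldehyde; 3 methyl (R)-3-[(tert-butyldimethylsilyl)oxy]-2-hydroxypropanoate
Product: 6 methyl (S)-2-[2-(allyloxy)-4-formyl-6-methoxyphenoxy]-3-[(tert-butyldimethylsilyl)oxy]propanoate
Conditions: PPh3, DIAD, THF, 0 °C to rt
Reagents that add atoms: none
Why: Mitsunobu etherification of an α-hydroxy ester with an acidic phenol (para formyl) should proceed by SN2 displacement of the alkoxyphosphonium with inversion, turning the (R)-carbinol into the (S)-aryl ether that becomes C3 of the dioxane.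

Step 5
Reactants: 6 methyl (S)-2-[2-(allyloxy)-4-formyl-6-methoxyphenoxy]-3-[(tert-butyldimethylsilyl)oxy]propanoate
Product: 7 methyl (S)-2-[2-(allyloxy)-4-(1,3-dioxolan-2-yl)-6-methoxyphenoxy]-3-[(tert-butyldimethylsilyl)oxy]propanoate
Conditions: TMSOCH2CH2OTMS, TMSOTf (cat.), CH2Cl2, −78 to −20 °C; pyridine quench
Reagents that add atoms: 1,2-bis(trimethylsilyloxy)ethane, C[Si](C)(C)OCCO[Si](C)(C)C
Why: Noyori acetalisation at low temperature should mask the aryl aldehyde as a 1,3-dioxolane without cleaving the silyl ether or epimerising the α-aryloxy ester, so that the next two steps address only the ester carbon.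

Step 6
Reactants: 7 methyl (S)-2-[2-(allyloxy)-4-(1,3-dioxolan-2-yl)-6-methoxyphenoxy]-3-[(tert-butyldimethylsilyl)oxy]propanoate
Product: 8 (S)-2-[2-(allyloxy)-4-(1,3-dioxolan-2-yl)-6-methoxyphenoxy]-3-[(tert-butyldimethylsilyl)oxy]propanal
Conditions: i-Bu2AlH (1.1 equiv), CH2Cl2, −78 °C; MeOH, then aq. KNaC4H4O6 (potassium sodium tartrate)
Reagents that add atoms: none
Why: Partial reduction of an α-alkoxy ester with i-Bu2AlH at −78 °C should stop at the chelated aluminium hemiacetal, which releases the aldehyde only on quench, and the stereocentre should hold if the crude aldehyde is kept cold and used at once.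

Step 7
Reactants: 9 4-bromo-2,6-dimethoxyphenol
Product: 10 2-(allyloxy)-5-bromo-1,3-dimethoxybenzene
Conditions: allyl bromide, K2CO3, DMF, rt
Reagents that add atoms: allyl bromide, C=CCBr
Why: Williamson etherification should give an allyl ether that tolerates bromine–lithium exchange and is later removed together with the ring B allyl group.

Step 8
Reactants: 10 2-(allyloxy)-5-bromo-1,3-dimethoxybenzene; 8 (S)-2-[2-(allyloxy)-4-(1,3-dioxolan-2-yl)-6-methoxyphenoxy]-3-[(tert-butyldimethylsilyl)oxy]propanal
Product: 12 (2S)-1-[4-(allyloxy)-3,5-dimethoxyphenyl]-2-[2-(allyloxy)-4-(1,3-dioxolan-2-yl)-6-methoxyphenoxy]-3-[(tert-butyldimethylsilyl)oxy]propan-1-ol as a mixture of C1 epimers, via aryllithium 11 (not isolated)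
Conditions: n-BuLi, THF, −78 °C; then 8, −78 °C; aq. NH4Cl
Reagents that add atoms: none
Why: Bromine–lithium exchange followed by 1,2-addition of the aryllithium to the aldehyde should form the C2–ring A bond, and no facial selectivity is required because the new carbinol centre is erased in step 11.

Step 9
Reactants: 12 (2S)-1-[4-(allyloxy)-3,5-dimethoxyphenyl]-2-[2-(allyloxy)-4-(1,3-dioxolan-2-yl)-6-methoxyphenoxy]-3-[(tert-butyldimethylsilyl)oxy]propan-1-ol
Product: 13 3-(allyloxy)-4-{[(2S)-1-[4-(allyloxy)-3,5-dimethoxyphenyl]-1,3-dihydroxypropan-2-yl]oxy}-5-methoxybenzaldehyde as a mixture of C1 epimers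
Conditions: 1 M HCl (aq), THF, rt
Reagents that add atoms: water, O
Why: Mild aqueous acid hydrolysis should remove the primary silyl ether and the dioxolane in one operation while the allyl ethers stay, and any reversible ionisation of the carbinol only epimerises a centre that is not yet defined.

Step 10
Reactants: 13 3-(allyloxy)-4-{[(2S)-1-[4-(allyloxy)-3,5-dimethoxyphenyl]-1,3-dihydroxypropan-2-yl]oxy}-5-methoxybenzaldehyde
Product: 14 3-hydroxy-4-{[(2S)-1,3-dihydroxy-1-(4-hydroxy-3,5-dimethoxyphenyl)propan-2-yl]oxy}-5-methoxybenzaldehyde as a mixture of C1 epimers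
Conditions: Pd(PPh3)4 (cat.), morpholine, THF, rt
Reagents that add atoms: none
Why: Tsuji–Trost-type deallylation (π-allyl complex of zerovalent palladium, trapped by morpholine) should free both phenols under neutral conditions, so that the cyclisation precursor is obtained without premature ionisation.

Step 11
Reactants: 14 3-hydroxy-4-{[(2S)-1,3-dihydroxy-1-(4-hydroxy-3,5-dimethoxyphenyl)propan-2-yl]oxy}-5-methoxybenzaldehyde (both C1 epimers)
Product: 16 (2S,3S)-2-(4-hydroxy-3,5-dimethoxyphenyl)-3-(hydroxymethyl)-5-methoxy-2,3-dihydro-1,4-benzodioxine-7-carbaldehyde, via quinone methide 15 (not isolated)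
Conditions: TsOH·H2O (0.2 equiv), MeCN (0.01 M), rt to 50 °C; aq. NaHCO3
Reagents that add atoms: none
Why: Protonation of the benzylic hydroxyl and loss of water, pushed by the para hydroxyl of ring A, should give the planar para-quinone methide 15 from either epimer of 14, so the carbinol configuration is erased before the ring closes. The closest known reaction type is the acid-mediated cyclisation of phenolic aryl glycerol aryl ethers to 2-aryl-1,4-benzodioxanes, together with the acid equilibration of cis to trans isomers in that series. The ring B phenol O1 then adds to the methide carbon C2 in a 6-exo-trig closure that forms the O1–C2 bond and the dioxane ring. The new stereocentre C2 is controlled by the existing centre C3: the addition is reversible under acid, so the product should collect in the trans isomer with aryl and hydroxymethyl both pseudo-equatorial on the half-chair, which is (2S,3S) because C3 is S. The step needs diastereoselectivity at C2 and chemoselectivity for O1 over the primary hydroxyl; the first is secured by thermodynamic control from C3, the second by ring size (six-membered dioxane against a strained oxetane) and by high dilution. C3 is never ionised, and mild acid at moderate temperature is chosen so that the methide does not tautomerise to the C2=C3 enol ether, which would erode C3.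

Step 12
Reactants: 16 (2S,3S)-2-(4-hydroxy-3,5-dimethoxyphenyl)-3-(hydroxymethyl)-5-methoxy-2,3-dihydro-1,4-benzodioxine-7-carbaldehyde
Product: 17 methyl (E)-3-[(2S,3S)-2-(4-hydroxy-3,5-dimethoxyphenyl)-3-(hydroxymethyl)-5-methoxy-2,3-dihydro-1,4-benzodioxin-7-yl]prop-2-enoate
Conditions: Ph3P=CHCO2Me, CH2Cl2, rt to 40 °C
Reagents that add atoms: methyl (triphenylphosphoranylidene)acetate, COC(=O)C=P(c1ccccc1)(c1ccccc1)c1ccccc1
Why: Wittig olefination with a stabilised ylide should give the (E)-enoate selectively and tolerate the free phenol and primary alcohol, since the ylide is too weak a base to open the dioxane.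

Step 13
Reactants: 17 methyl (E)-3-[(2S,3S)-2-(4-hydroxy-3,5-dimethoxyphenyl)-3-(hydroxymethyl)-5-methoxy-2,3-dihydro-1,4-benzodioxin-7-yl]prop-2-enoate
Product: 18 4-[(2S,3S)-3-(hydroxymethyl)-7-[(E)-3-hydroxyprop-1-en-1-yl]-5-methoxy-2,3-dihydro-1,4-benzodioxin-2-yl]-2,6-dimethoxyphenol (target)
Conditions: i-Bu2AlH (excess), CH2Cl2/THF, −78 to −20 °C; aq. KNaC4H4O6 (potassium sodium tartrate)
Reagents that add atoms: none
Why: 1,2-Reduction of the α,β-unsaturated ester with excess i-Bu2AlH (part is consumed by the two OH groups) should give the (E)-allylic alcohol without touching the alkene or the stereocentres, and the neutral tartrate work-up protects the acid-sensitive cinnamyl alcohol.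

**Compound list**

1 | methyl (R)-2,2-dimethyl-1,3-dioxolane-4-carboxylate | COC(=O)[C@H]1COC(C)(C)O1 | starting material
2 | methyl (R)-2,3-dihydroxypropanoate | COC(=O)[C@H](O)CO | intermediate
3 | methyl (R)-3-[(tert-butyldimethylsilyl)oxy]-2-hydroxypropanoate | COC(=O)[C@H](O)CO[Si](C)(C)C(C)(C)C | intermediate
4 | 3,4-dihydroxy-5-methoxybenzaldehyde | COc1cc(C=O)cc(O)c1O | starting material
5 | 3-(allyloxy)-4-hydroxy-5-methoxybenzaldehyde | COc1cc(C=O)cc(OCC=C)c1O | intermediate
6 | methyl (S)-2-[2-(allyloxy)-4-formyl-6-methoxyphenoxy]-3-[(tert-butyldimethylsilyl)oxy]propanoate | COC(=O)[C@H](CO[Si](C)(C)C(C)(C)C)Oc1c(OC)cc(C=O)cc1OCC=C | intermediate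
7 | methyl (S)-2-[2-(allyloxy)-4-(1,3-dioxolan-2-yl)-6-methoxyphenoxy]-3-[(tert-butyldimethylsilyl)oxy]propanoate | COC(=O)[C@H](CO[Si](C)(C)C(C)(C)C)Oc1c(OC)cc(C2OCCO2)cc1OCC=C | intermediate
8 | (S)-2-[2-(allyloxy)-4-(1,3-dioxolan-2-yl)-6-methoxyphenoxy]-3-[(tert-butyldimethylsilyl)oxy]propanal | O=C[C@H](CO[Si](C)(C)C(C)(C)C)Oc1c(OC)cc(C2OCCO2)cc1OCC=C | intermediate
9 | 4-bromo-2,6-dimethoxyphenol | COc1cc(Br)cc(OC)c1O | starting material
10 | 2-(allyloxy)-5-bromo-1,3-dimethoxybenzene | COc1cc(Br)cc(OC)c1OCC=C | intermediate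
11 | [4-(allyloxy)-3,5-dimethoxyphenyl]lithium (not isolated) | COc1cc([Li])cc(OC)c1OCC=C | intermediate
12 | (2S)-1-[4-(allyloxy)-3,5-dimethoxyphenyl]-2-[2-(allyloxy)-4-(1,3-dioxolan-2-yl)-6-methoxyphenoxy]-3-[(tert-butyldimethylsilyl)oxy]propan-1-ol, both C1 epimers | COc1cc(C(O)[C@H](CO[Si](C)(C)C(C)(C)C)Oc2c(OC)cc(C3OCCO3)cc2OCC=C)cc(OC)c1OCC=C | intermediate
13 | 3-(allyloxy)-4-{[(2S)-1-[4-(allyloxy)-3,5-dimethoxyphenyl]-1,3-dihydroxypropan-2-yl]oxy}-5-methoxybenzaldehyde, both C1 epimers | COc1cc(C(O)[C@H](CO)Oc2c(OC)cc(C=O)cc2OCC=C)cc(OC)c1OCC=C | intermediate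
14 | 3-hydroxy-4-{[(2S)-1,3-dihydroxy-1-(4-hydroxy-3,5-dimethoxyphenyl)propan-2-yl]oxy}-5-methoxybenzaldehyde, both C1 epimers | COc1cc(C(O)[C@H](CO)Oc2c(O)cc(C=O)cc2OC)cc(OC)c1O | intermediate
15 | 4-{[(2R)-1-(3,5-dimethoxy-4-oxocyclohexa-2,5-dien-1-ylidene)-3-hydroxypropan-2-yl]oxy}-3-hydroxy-5-methoxybenzaldehyde, para-quinone methide, same spatial arrangement as 14 (not isolated) | COC1=CC(=C[C@H](CO)Oc2c(O)cc(C=O)cc2OC)C=C(OC)C1=O | intermediate
16 | (2S,3S)-2-(4-hydroxy-3,5-dimethoxyphenyl)-3-(hydroxymethyl)-5-methoxy-2,3-dihydro-1,4-benzodioxine-7-carbaldehyde | COc1cc([C@@H]2Oc3cc(C=O)cc(OC)c3O[C@H]2CO)cc(OC)c1O | intermediate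
17 | methyl (E)-3-[(2S,3S)-2-(4-hydroxy-3,5-dimethoxyphenyl)-3-(hydroxymethyl)-5-methoxy-2,3-dihydro-1,4-benzodioxin-7-yl]prop-2-enoate | COc1cc([C@@H]2Oc3cc(/C=C/C(=O)OC)cc(OC)c3O[C@H]2CO)cc(OC)c1O | intermediate
18 | 4-[(2S,3S)-3-(hydroxymethyl)-7-[(E)-3-hydroxyprop-1-en-1-yl]-5-methoxy-2,3-dihydro-1,4-benzodioxin-2-yl]-2,6-dimethoxyphenol | COc1cc([C@@H]2Oc3cc(/C=C/CO)cc(OC)c3O[C@H]2CO)cc(OC)c1O | target

**Totals**

Total step count: 13.
Longest linear sequence: 11 steps (1, 2, 4, 5, 6, 8, 9, 10, 11, 12, 13).

**Steps most likely to fail**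

Step 11. The closure may stop at a kinetic mixture of cis and trans isomers, and prolonged acid may let the methide tautomerise to the C2=C3 enol ether or lose formaldehyde, which would erode C3. The fallback sets out from 14 and comes back at 16; it replaces acid ionisation by halide activation. TMSBr in CH2Cl2 at rt should convert the benzylic hydroxyl of 14 selectively into the bromide, giving 4-{[(2S)-1-bromo-3-hydroxy-1-(4-hydroxy-3,5-dimethoxyphenyl)propan-2-yl]oxy}-3-hydroxy-5-methoxybenzaldehyde F1; transient silyl ethers on the other hydroxyls fall off on work-up. Shaking a CH2Cl2 solution of F1 with aqueous NaHCO3 should eliminate HBr to the same quinone methide 15 at neutral pH, where the ring B phenol adds without strong acid to give 16. Any cis isomer would be removed by chromatography.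

Step 3. The single equivalent of allyl bromide may be shared between the two phenoxide oxygens, or double allylation may occur. The fallback sets out from 4 and comes back at 5; it uses the innate preference of weak-base alkylation for the more acidic 4-OH. PMBCl, NaHCO3 and NaI in DMF at 40 °C should give 3-hydroxy-5-methoxy-4-[(4-methoxybenzyl)oxy]benzaldehyde F2. Allyl bromide and K2CO3 in DMF should then give 3-(allyloxy)-5-methoxy-4-[(4-methoxybenzyl)oxy]benzaldehyde F3. TFA with anisole in CH2Cl2 at 0 °C should remove the PMB group and return 5.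

Step 6. Over-reduction to the primary alcohol and epimerisation or β-elimination of the α-aryloxy aldehyde during work-up are the likely failures; step 8 shares this sensitivity. The fallback sets out from 7 and comes back at 8; it separates reduction and oxidation. i-Bu2AlH (2.5 equiv) in CH2Cl2 at −78 to 0 °C should give (R)-2-[2-(allyloxy)-4-(1,3-dioxolan-2-yl)-6-methoxyphenoxy]-3-[(tert-butyldimethylsilyl)oxy]propan-1-ol F4, which has the same spatial arrangement and a changed CIP letter. The work-up is kept neutral so that the silyl group does not move between the two primary oxygens. Dess–Martin periodinane with NaHCO3 in CH2Cl2 at 0 °C should then give 8, used crude in step 8.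

**Further compounds**

F1 | step 11 | 4-{[(2S)-1-bromo-3-hydroxy-1-(4-hydroxy-3,5-dimethoxyphenyl)propan-2-yl]oxy}-3-hydroxy-5-methoxybenzaldehyde, both C1 epimers | COc1cc(C(Br)[C@H](CO)Oc2c(O)cc(C=O)cc2OC)cc(OC)c1O
F2 | step 3 | 3-hydroxy-5-methoxy-4-[(4-methoxybenzyl)oxy]benzaldehyde | COc1ccc(COc2c(O)cc(C=O)cc2OC)cc1
F3 | step 3 | 3-(allyloxy)-5-methoxy-4-[(4-methoxybenzyl)oxy]benzaldehyde | COc1ccc(COc2c(OCC=C)cc(C=O)cc2OC)cc1
F4 | step 6 | (R)-2-[2-(allyloxy)-4-(1,3-dioxolan-2-yl)-6-methoxyphenoxy]-3-[(tert-butyldimethylsilyl)oxy]propan-1-ol | OC[C@H](CO[Si](C)(C)C(C)(C)C)Oc1c(OC)cc(C2OCCO2)cc1OCC=C
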